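## Structural features

Giganteone A (24) is an unsymmetrical dimer of a diarylnonanoid that holds four benzene rings, two nine-carbon keto chains and no stereocentre. Ring A is a 2,6-dihydroxyphenyl ketone (C1 acyl, C2 and C6 hydroxyl) whose acyl chain, a carbonyl followed by eight methylenes, ends in ring C, a 3,4-dihydroxyphenyl group, and ring A is bonded through its C3 to C2 of ring B. Ring B is a 1,2,4,5-tetrasubstituted catechol in which C1 carries eight methylenes and a carbonyl that ends in ring D (a second 2,6-dihydroxyphenyl ketone), C4 and C5 carry hydroxyls, and C3 and C6 carry hydrogen. The biaryl axis has only two ortho substituents (the C2 hydroxyl of ring A and the C1 methylene of ring B), so it rotates freely and raises no stereochemical question. The only stereocentres of the plan are the adjacent sp3 carbons C1 and C2 of ring B that the cycloaddition creates, and both are erased on aromatization. The two catechols, which are easily oxidised to o-quinones, and the two chelated o-hydroxyaryl ketones are the fragile groups, so the phenols are freed only at the end. The real difficulty is that the two halves are nearly identical and that the bond joining them lies between two electron-rich rings with several nucleophilic positions each, so that functionalising a preformed half is regiochemically ambiguous. The key step avoids this by treating C3–C4(O)–C5(O)–C6 of ring B as a 2,3-dioxygenated butadiene and C1–C2 as an alkene that already carries the chain and ring A.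

## Logic of the disconnections

**24 ⇒ 23.** The six aryl O–CH3 bonds on rings A, C and D are cut. Methyl ethers survive organolithiums, acid, heat and bromine, so all earlier chemistry runs on robust material. The forward step must be one exhaustive Lewis-acid dealkylation that tolerates two ketones and the free ring B catechol already present in 23.

**23 ⇒ 21 (through 22).** The aromatic ring B is taken back to a cyclohexene: C4–O and C5–O become an enediol bis(silyl) ether, C1 regains a nitro group and C2 a hydrogen. A catechol is the tautomer of a cyclohex-3-ene-1,2-dione, and that dione arises from the saturated nitro dione 22 by loss of HNO2, so the arene becomes a Diels–Alder retron. The forward demands are an oxidant that attacks the enediol ether faster than three methoxyarenes, and an acidic hydrogen placed for the elimination. The C5 carbonyl of 22 supplies the latter at C6 and steers the elimination into the ring. This matters because in 21 the C2 hydrogen is cis to the nitro group and cannot serve an anti elimination, while an unactivated elimination could also run into the side chain.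

**21 ⇒ 19 + 20.** The C2–C3 and C1–C6 bonds are cut. Ring B falls into a symmetric four-carbon diene holding both oxygens and an alkene holding everything else; the nitro group activates first and leaves later. All four rings and both chains converge here with no biaryl coupling and no regiochemical question. The forward step must force a thermal cycloaddition onto a trisubstituted, donor-substituted nitroalkene while the silyl enol ethers survive.

**19 ⇒ 11 + 18.** The C1=C2 double bond of the future ring B is cut, a nitroaldol-condensation retron. It divides the molecule into halves of similar size. The forward step must condense a long-chain primary nitroalkane with an ortho-substituted aldehyde at near 1:1 stoichiometry, give the (E) alkene under thermodynamic control, and leave both hindered ketones alone.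

**11 ⇒ 8 + 6, and 8 ⇒ 7.** The ring A C1–acyl bond is cut. C1 lies between two methoxy groups and is the most acidic ring position, so it can be lithiated. The C3 aldehyde carbon is already present in 7. A late formylation is avoided because it would have to choose between ring A and the equally electron-rich ring C. The forward step needs the aldehyde masked as an acetal and an acyl donor that stops at the ketone.

**6 ⇒ 5 ⇒ 4 ⇒ 1 + 2.** The amide C–N bond, the benzylic CH2 (back to a ketone) and the ring C aryl–acyl bond are cut. Friedel–Crafts acylation of 2 is para-selective, and 1 supplies the nine-carbon chain with differentiated ends. The forward sequence must remove the benzylic carbonyl without touching the ester.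

**18 ⇒ 17 ⇒ 14 + 15, and 14 ⇒ 12.** The C–NO2 bond, the ring D aryl–acyl bond and the amide bond are cut. 12 holds exactly the ten chain carbons, and 15 lithiates between its methoxy groups. The forward steps require the aryllithium to acylate faster than it alkylates the primary bromide, and the nitrogen of the ambident nitrite ion to be alkylated in preference to its oxygen.

## Other disconnections considered

Alternative 1: Ring B is removed entirely by cutting C1–C2, C3–C4 and C5–C6, with ring A and the first chain carbon held together by an ester. In the forward sense, CpCo(CO)2 would cyclotrimerize the tethered diyne 2-ethynyl-5-methoxyphenyl prop-2-ynoate A1 with bis(pinacolatoboryl)ethyne A2 to the benzo[c]chromenone bis(boronate) A3, closing ring B and the pyranone ring together.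
- In favour: three C–C bonds and two rings form in one catalytic step. The tether of A1 fixes the regiochemistry. The two C–B bonds of A3 are latent catechol oxygens, the lactone oxygen is the ring A C2 hydroxyl, and the lactone carbonyl is the first carbon of the ring B chain.
- Against: the aryl propiolate A1 is a reluctant tether, since the ester prefers the conformation that holds the alkynes apart, and it is electrophilic. The two terminal alkynes of A1 invite homotrimerization, so the hindered A2 would be needed in excess. A3 holds only one of the eighteen chain carbons and neither ring C nor ring D. The lactone must then be reduced and homologated, and ring A acylated at the crowded carbon between its oxygens, all in linear fashion.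
- Comparison: on the key step alone it is the better plan in bond count (three bonds and two rings against two bonds and one ring). It is the equal in regiocontrol (tether against symmetric diene). Its mechanism (cobaltacyclopentadiene, alkyne insertion, reductive elimination) runs under neutral conditions without the forcing temperature expected for the chosen cycloaddition, which is a point in its favour. On structure and step economy it is weaker, because the chosen plan unites all four rings and both chains at the key step and needs two steps afterwards.

Alternative 2: Both bonds to the ring A ketone carbon are cut. In the forward sense, the biaryl iodide A4, the B-alkyl-9-borabicyclononane A5 and carbon monoxide A6 would combine under PdCl2(dppf) and K3PO4 to give the ketone A7. The terminal alkene of A7 is the handle for a second coupling of the same kind that would attach ring D.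
- In favour: a ketone flanked by two methoxy groups is made catalytically without organolithium reagents. A6 is the simplest one-carbon unit available, and one reaction type serves for both aryl ketones.
- Against: ring B is not built. It must be carried in with four substituents, and the biaryl bond of A4 needs a separate cross-coupling followed by iodination between two methoxy groups. The iodide A4 is doubly ortho-substituted, so direct coupling without uptake of A6, β-hydride elimination and hydrodehalogenation are plausible competitors. The free alkene of A4 must never meet a borane, and A6 must be handled under pressure.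
- Comparison: the catalytic cycle is well understood (oxidative addition to zerovalent palladium, insertion of A6 to a divalent acylpalladium, transmetalation, reductive elimination), so it is the equal or the better in predictability of the bond-forming event. On paper it could be the better plan in step count if A4 is reached in three or four operations, and it is the equal in convergence. It is weaker on structure: the one difficult bond (ring A to ring B) is left to a conventional coupling of two ortho-substituted, electron-rich partners, and it relies twice on the most hindered class of carbonylative coupling.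

Alternative 3: The C3(ring A)–C2(ring B) biaryl bond is cut, with a lactone between the ring A C2 oxygen and the carbon that becomes the first chain carbon on ring B. In the forward sense, a Hurtley condensation of resorcinol A8 with 2-bromo-4,5-dimethoxybenzoic acid A9, using CuSO4 in aqueous NaOH, would give the lactone A10.
- In favour: one step in water from two inexpensive compounds. The biaryl bond forms only at C4 of A8, the ring B oxygens are in place, and the ring A oxygens of A10 are differentiated (lactone against free hydroxyl).
- Against: the downstream burden is that of alternative 1. The lactone carbonyl of A10 must be reduced and extended by eight carbons plus ring D, and ring A must be C-acylated between its oxygens next to the biaryl. Protodebromination and decarboxylation of A9 are expected to limit the efficiency of the condensation.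
- Comparison: it is the better plan for access to the oxygenated biaryl core (one step against the eleven operations that lead to 23) and for simplicity and cost of the key step. It is the equal in regiocontrol and in freedom from stereochemical issues. It is weaker in convergence and overall step economy, because two nine-carbon chains must be grafted in sequence, one by acylation at the most hindered site of ring A. The chosen plan forms that aryl–acyl bond early on a monocyclic arene.

Key step: step 10

Remarks on the chemistry
- The (E) alkene of 19 (aryl trans to nitro) and the trans aryl/nitro relationship in 21 agree with each other under suprafacial addition; 21 and 22 are racemic and both centres vanish at 23.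
- Two design choices deserve a word. The ring A aldehyde carbon comes from 7 and not from a late formylation, which would compete with ring C. After the cycloaddition the enediol ether is oxidised before HNO2 is lost, so the elimination is carbonyl-activated and directed into the ring.
- Assumption: 1, 2, 7, 12, 15 and 20 are purchased.

## Route

Step 1
Reactants: 1 9-methoxy-9-oxononanoic acid; 2 1,2-dimethoxybenzene
Product: 4 methyl 9-(3,4-dimethoxyphenyl)-9-oxononanoate, via methyl 9-chloro-9-oxononanoate 3 (not isolated)
Conditions: (COCl)2, cat. DMF, CH2Cl2, 0 °C to rt; then 2, AlCl3, CH2Cl2, 0 °C to rt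
Reagents that add atoms: none
Why: Acid chloride formation followed by Friedel–Crafts acylation; 2 should react para to a methoxy group, and the ester survives as its AlCl3 complex when more than two equivalents of Lewis acid are used.

Step 2
Reactants: 4 methyl 9-(3,4-dimethoxyphenyl)-9-oxononanoate
Product: 5 methyl 9-(3,4-dimethoxyphenyl)nonanoate
Conditions: Et3SiH, TFA, rt
Reagents that add atoms: none
Why: Ionic hydrogenation: the benzylic cation stabilised by the para methoxy group is reduced by hydride transfer twice (C=O to CH2), while the ester and the aryl ethers are inert to these conditions.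

Step 3
Reactants: 5 methyl 9-(3,4-dimethoxyphenyl)nonanoate
Product: 6 9-(3,4-dimethoxyphenyl)-N-methoxy-N-methylnonanamide
Conditions: MeNH(OMe)·HCl, i-PrMgCl, THF, −20 °C to 0 °C
Reagents that add atoms: N,O-dimethylhydroxylamine hydrochloride, CNOC.Cl
Why: Direct aminolysis of the ester by the chloromagnesium amide of the alkoxyamine (Weinreb amide formation); the chelated tetrahedral adduct prevents further attack.

Step 4
Reactants: 7 2,4-dimethoxybenzaldehyde
Product: 8 1-(dimethoxymethyl)-2,4-dimethoxybenzene
Conditions: HC(OMe)3, MeOH, cat. p-TsOH, rt; Et3N quench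
Reagents that add atoms: trimethyl orthoformate, COC(OC)OC; methanol, CO
Why: Acid-catalysed acetalization with the orthoformate as water scavenger masks the aldehyde against the organolithium of the next step.

Step 5
Reactants: 8 1-(dimethoxymethyl)-2,4-dimethoxybenzene; 6 9-(3,4-dimethoxyphenyl)-N-methoxy-N-methylnonanamide
Product: 11 3-[9-(3,4-dimethoxyphenyl)nonanoyl]-2,4-dimethoxybenzaldehyde, via [3-(dimethoxymethyl)-2,6-dimethoxyphenyl]lithium 9 (not isolated), via 1-[3-(dimethoxymethyl)-2,6-dimethoxyphenyl]-9-(3,4-dimethoxyphenyl)nonan-1-one 10 (not isolated)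
Conditions: n-BuLi, THF, 0 °C; then 6, −78 °C to 0 °C; then 1 M HCl, THF, rt
Reagents that add atoms: water, O
Why: Directed ortho-metalation at the carbon flanked by both methoxy groups, then Weinreb ketone synthesis in which the chelated adduct blocks over-addition; aqueous acid releases the ketone and hydrolyses the acetal in the same flask.

Step 6
Reactants: 12 10-bromodecanoic acid
Product: 14 10-bromo-N-methoxy-N-methyldecanamide, via 10-bromodecanoyl chloride 13 (not isolated)
Conditions: (COCl)2, cat. DMF, CH2Cl2, 0 °C to rt; evaporate; then MeNH(OMe)·HCl, pyridine, CH2Cl2, 0 °C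
Reagents that add atoms: N,O-dimethylhydroxylamine hydrochloride, CNOC.Cl
Why: Acid chloride formation and amidation; the weakly nucleophilic alkoxyamine acylates at 0 °C far faster than it displaces the primary bromide.

Step 7
Reactants: 15 1,3-dimethoxybenzene; 14 10-bromo-N-methoxy-N-methyldecanamide
Product: 17 10-bromo-1-(2,6-dimethoxyphenyl)decan-1-one, via (2,6-dimethoxyphenyl)lithium 16 (not isolated)
Conditions: n-BuLi, THF, 0 °C to rt; then added to 14, THF, −78 °C to −20 °C; NH4Cl
Reagents that add atoms: none
Why: Directed ortho-metalation of 15 between its methoxy groups and Weinreb ketone synthesis; at low temperature, with the aryllithium added to the amide, acyl addition should outrun SN2 attack at the primary bromide.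

Step 8
Reactants: 17 10-bromo-1-(2,6-dimethoxyphenyl)decan-1-one
Product: 18 1-(2,6-dimethoxyphenyl)-10-nitrodecan-1-one
Conditions: NaNO2, phloroglucinol, DMF, rt
Reagents that add atoms: sodium nitrite, [Na+].[O-]N=O
Why: Kornblum displacement: in DMF the ambident nitrite ion alkylates mainly at nitrogen on a primary bromide, and phloroglucinol scavenges the nitrite ester by-product so that it cannot nitrosate the nitroalkane.

Step 9
Reactants: 11 3-[9-(3,4-dimethoxyphenyl)nonanoyl]-2,4-dimethoxybenzaldehyde; 18 1-(2,6-dimethoxyphenyl)-10-nitrodecan-1-one
Product: 19 (E)-1-{3-[9-(3,4-dimethoxyphenyl)nonanoyl]-2,4-dimethoxyphenyl}-11-(2,6-dimethoxyphenyl)-2-nitroundec-1-en-11-one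
Conditions: NH4OAc, AcOH, 100 °C
Reagents that add atoms: none
Why: Henry (nitroaldol) condensation with dehydration in the same pot; reversible addition and elimination lead to the more stable (E) alkene with aryl trans to nitro, and the two di-ortho-substituted aryl ketones are too hindered to condense.

Step 10
Reactants: 19 (E)-1-{3-[9-(3,4-dimethoxyphenyl)nonanoyl]-2,4-dimethoxyphenyl}-11-(2,6-dimethoxyphenyl)-2-nitroundec-1-en-11-one; 20 2,3-bis(trimethylsilyloxy)buta-1,3-diene
Product: 21 racemic 1-(3-{6-[9-(2,6-dimethoxyphenyl)-9-oxononyl]-6-nitro-3,4-bis(trimethylsilyloxy)cyclohex-3-en-1-yl}-2,6-dimethoxyphenyl)-9-(3,4-dimethoxyphenyl)nonan-1-one, relative configuration 1R*,6S* at the cyclohexene carbons (nitro trans to aryl)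
Conditions: 20 (5 equiv), BHT (cat.), PhMe, sealed tube, 140 °C; chromatography on Et3N-deactivated silica
Reagents that add atoms: none
Why: Thermal normal-electron-demand Diels–Alder reaction: the HOMO of diene 20 and the LUMO of the nitro-activated alkene of 19 combine in one concerted but asynchronous event, the bond to the benzylic carbon (C2–C3) being more advanced than the bond to the nitro-bearing carbon (C1–C6). The closest known reaction type is the cycloaddition of β-alkyl-β-nitrostyrenes with 2-silyloxy- and 2,3-dioxygenated butadienes, in which the nitroalkene serves as a masked alkyne. Ring B is closed as a six-membered carbocycle by intermolecular [4+2] cycloaddition, suprafacial on both partners, with four carbons from 20 and two from 19. The two new stereocentres, quaternary C1 (nitro, chain) and tertiary C2 (aryl, H), are set relative to each other by the (E) geometry of 19, which suprafacial addition transfers unchanged, so aryl and nitro end up trans; with no chiral element present the adduct is racemic, and because 20 has no terminal substituents endo or exo approach creates no further isomers. No regiochemical question arises because the two termini of 20 are equivalent. The selectivity needed is chemoselectivity: the nitro group lowers the LUMO of the C=C bond far below that of the two twisted, hindered aryl ketones, and the absence of any Lewis acid disfavours the competing path in which the nitroalkene acts as a heterodiene toward one enol ether double bond. Excess 20, a radical inhibitor and strict exclusion of acid should keep the diene and the silyl enol ethers of 21 intact during the long heating that this trisubstituted, donor-substituted dienophile requires. Both stereocentres are destroyed in step 11, so their configuration has no bearing on the target.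

Step 11
Reactants: 21 racemic 1-(3-{6-[9-(2,6-dimethoxyphenyl)-9-oxononyl]-6-nitro-3,4-bis(trimethylsilyloxy)cyclohex-3-en-1-yl}-2,6-dimethoxyphenyl)-9-(3,4-dimethoxyphenyl)nonan-1-one
Product: 23 1-(3-{2-[9-(2,6-dimethoxyphenyl)-9-oxononyl]-4,5-dihydroxyphenyl}-2,6-dimethoxyphenyl)-9-(3,4-dimethoxyphenyl)nonan-1-one, via ring B nitro 1,2-dione 22 (not isolated)
Conditions: Br2 (1.0 equiv, slow addition), CH2Cl2, −78 °C; then Et3N, MeOH, −78 °C to rt; pH 7 buffer work-up under argon
Reagents that add atoms: none
Why: Bromine oxidises the enediol bis(silyl) ether to the 1,2-dione (the standard conversion of acyloin-derived bis(silyloxy)alkenes) much faster than it attacks a methoxyarene at −78 °C. In 22 the nitro group is β to the C5 carbonyl, so Et3N removes a C6 hydrogen and nitrite leaves by E1cB, and two enolizations of the resulting cyclohex-3-ene-1,2-dione give the catechol. Methanol traps the silyl bromide, and the neutral work-up keeps nitrite from nitrosating the product.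

Step 12
Reactants: 23 1-(3-{2-[9-(2,6-dimethoxyphenyl)-9-oxononyl]-4,5-dihydroxyphenyl}-2,6-dimethoxyphenyl)-9-(3,4-dimethoxyphenyl)nonan-1-one
Product: 24 giganteone A
Conditions: BBr3 (excess), CH2Cl2, −78 °C to rt; then MeOH, H2O, 0 °C; argon throughout
Reagents that add atoms: none
Why: Exhaustive Lewis-acid demethylation: each ether oxygen binds boron and bromide attacks the methyl group by SN2, the four ethers ortho to a ketone being accelerated by chelation; hydrolysis of the aryl borates on work-up frees all eight phenols, and the ketones are untouched.

## Compound list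

1 | 9-methoxy-9-oxononanoic acid (monomethyl azelate) | COC(=O)CCCCCCCC(=O)O | starting material
2 | 1,2-dimethoxybenzene | COc1ccccc1OC | starting material
3 | methyl 9-chloro-9-oxononanoate | COC(=O)CCCCCCCC(Cl)=O | intermediate
4 | methyl 9-(3,4-dimethoxyphenyl)-9-oxononanoate | COC(=O)CCCCCCCC(=O)c1ccc(OC)c(OC)c1 | intermediate
5 | methyl 9-(3,4-dimethoxyphenyl)nonanoate | COC(=O)CCCCCCCCc1ccc(OC)c(OC)c1 | intermediate
6 | 9-(3,4-dimethoxyphenyl)-N-methoxy-N-methylnonanamide | CON(C)C(=O)CCCCCCCCc1ccc(OC)c(OC)c1 | intermediate
7 | 2,4-dimethoxybenzaldehyde | COc1ccc(C=O)c(OC)c1 | starting material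
8 | 1-(dimethoxymethyl)-2,4-dimethoxybenzene | COc1ccc(C(OC)OC)c(OC)c1 | intermediate
9 | [3-(dimethoxymethyl)-2,6-dimethoxyphenyl]lithium | [Li]c1c(OC)ccc(C(OC)OC)c1OC | intermediate
10 | 1-[3-(dimethoxymethyl)-2,6-dimethoxyphenyl]-9-(3,4-dimethoxyphenyl)nonan-1-one | COC(OC)c1ccc(OC)c(C(=O)CCCCCCCCc2ccc(OC)c(OC)c2)c1OC | intermediate
11 | 3-[9-(3,4-dimethoxyphenyl)nonanoyl]-2,4-dimethoxybenzaldehyde | COc1ccc(C=O)c(OC)c1C(=O)CCCCCCCCc1ccc(OC)c(OC)c1 | intermediate
12 | 10-bromodecanoic acid | OC(=O)CCCCCCCCCBr | starting material
13 | 10-bromodecanoyl chloride | ClC(=O)CCCCCCCCCBr | intermediate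
14 | 10-bromo-N-methoxy-N-methyldecanamide | CON(C)C(=O)CCCCCCCCCBr | intermediate
15 | 1,3-dimethoxybenzene | COc1cccc(OC)c1 | starting material
16 | (2,6-dimethoxyphenyl)lithium | [Li]c1c(OC)cccc1OC | intermediate
17 | 10-bromo-1-(2,6-dimethoxyphenyl)decan-1-one | COc1cccc(OC)c1C(=O)CCCCCCCCCBr | intermediate
18 | 1-(2,6-dimethoxyphenyl)-10-nitrodecan-1-one | COc1cccc(OC)c1C(=O)CCCCCCCCC[N+](=O)[O-] | intermediate
19 | (E)-1-{3-[9-(3,4-dimethoxyphenyl)nonanoyl]-2,4-dimethoxyphenyl}-11-(2,6-dimethoxyphenyl)-2-nitroundec-1-en-11-one | COc1ccc(/C=C(\CCCCCCCCC(=O)c2c(OC)cccc2OC)[N+](=O)[O-])c(OC)c1C(=O)CCCCCCCCc1ccc(OC)c(OC)c1 | intermediate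
20 | 2,3-bis(trimethylsilyloxy)buta-1,3-diene | C=C(O[Si](C)(C)C)C(=C)O[Si](C)(C)C | starting material
21 | racemic 1-(3-{6-[9-(2,6-dimethoxyphenyl)-9-oxononyl]-6-nitro-3,4-bis(trimethylsilyloxy)cyclohex-3-en-1-yl}-2,6-dimethoxyphenyl)-9-(3,4-dimethoxyphenyl)nonan-1-one, relative configuration 1R*,6S* at the cyclohexene carbons, nitro trans to aryl (one enantiomer drawn) | [O-][N+](=O)[C@]1(CCCCCCCCC(=O)c2c(OC)cccc2OC)CC(O[Si](C)(C)C)=C(O[Si](C)(C)C)C[C@H]1c1ccc(OC)c(C(=O)CCCCCCCCc2ccc(OC)c(OC)c2)c1OC | intermediate
22 | racemic 1-(3-{2-[9-(2,6-dimethoxyphenyl)-9-oxononyl]-2-nitro-4,5-dioxocyclohexyl}-2,6-dimethoxyphenyl)-9-(3,4-dimethoxyphenyl)nonan-1-one, relative configuration 1R*,2S* at the cyclohexane carbons, nitro trans to aryl (one enantiomer drawn) | [O-][N+](=O)[C@]1(CCCCCCCCC(=O)c2c(OC)cccc2OC)CC(=O)C(=O)C[C@H]1c1ccc(OC)c(C(=O)CCCCCCCCc2ccc(OC)c(OC)c2)c1OC | intermediate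
23 | 1-(3-{2-[9-(2,6-dimethoxyphenyl)-9-oxononyl]-4,5-dihydroxyphenyl}-2,6-dimethoxyphenyl)-9-(3,4-dimethoxyphenyl)nonan-1-one | O=C(CCCCCCCCc1cc(O)c(O)cc1-c1ccc(OC)c(C(=O)CCCCCCCCc2ccc(OC)c(OC)c2)c1OC)c1c(OC)cccc1OC | intermediate
24 | giganteone A, 1-(3-{2-[9-(2,6-dihydroxyphenyl)-9-oxononyl]-4,5-dihydroxyphenyl}-2,6-dihydroxyphenyl)-9-(3,4-dihydroxyphenyl)nonan-1-one | O=C(CCCCCCCCc1cc(O)c(O)cc1-c1ccc(O)c(C(=O)CCCCCCCCc2ccc(O)c(O)c2)c1O)c1c(O)cccc1O | target

## Step count and least certain steps

Total: 12 steps. Longest linear sequence: 8 steps (1, 2, 3, 5, 9, 10, 11, 12).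

**Step 10 (key step).** The most likely failure is low conversion, because the dienophile is trisubstituted and bears a donor-substituted, ortho-substituted aryl group while the diene is only moderately reactive. At the temperature needed the diene may oligomerise. The adduct may lose HNO2 prematurely, and the acid set free would then strip the silyl groups. The nitroalkene may also react as a heterodiene to give a cyclic nitronate. The fallback replaces ring construction by a biaryl cross-coupling; it sets out from 5, 6 and 16 and rejoins the route at 24. Compound 5 is brominated on its only arene (NBS, MeCN), para to a methoxy group and ortho to the chain, to give methyl 9-(2-bromo-4,5-dimethoxyphenyl)nonanoate F1. This is converted as in step 3 into 9-(2-bromo-4,5-dimethoxyphenyl)-N-methoxy-N-methylnonanamide F2, which acylates 16 as in step 7 to give 9-(2-bromo-4,5-dimethoxyphenyl)-1-(2,6-dimethoxyphenyl)nonan-1-one F3. Separately, purchased 1-bromo-2,4-dimethoxybenzene F4 is deprotonated between its methoxy groups with lithium 2,2,6,6-tetramethylpiperidide (THF, −78 °C, no halogen–lithium exchange) and acylated with 6 to give 1-(3-bromo-2,6-dimethoxyphenyl)-9-(3,4-dimethoxyphenyl)nonan-1-one F5. Miyaura borylation (B2pin2, PdCl2(dppf), KOAc, dioxane) gives 9-(3,4-dimethoxyphenyl)-1-[2,6-dimethoxy-3-(4,4,5,5-tetramethyl-1,3,2-dioxaborolan-2-yl)phenyl]nonan-1-one F6. Suzuki–Miyaura coupling of F3 with F6 (Pd(OAc)2, SPhos, K3PO4, PhMe/H2O) gives octa-O-methylgiganteone A F7, and BBr3 as in step 12 gives 24.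

**Step 11.** The risks are competing electrophilic bromination of a methoxyarene, over-oxidation of the nascent catechol, and nitrosation by nitrite if the work-up turns acidic. The fallback reverses the order to elimination first and dehydrogenation second; it sets out from 21 and rejoins at 23. DBU in hot toluene removes HNO2 by anti elimination across C6–C1, since C6 carries the only ring hydrogen anti to the nitro group. The conjugated endocyclic diene should be favoured over elimination into the side chain. This gives racemic 1-(3-{2-[9-(2,6-dimethoxyphenyl)-9-oxononyl]-4,5-bis(trimethylsilyloxy)cyclohexa-2,4-dien-1-yl}-2,6-dimethoxyphenyl)-9-(3,4-dimethoxyphenyl)nonan-1-one F8. DDQ (one equivalent, PhMe, 0 °C) dehydrogenates it to the arene 1-(3-{2-[9-(2,6-dimethoxyphenyl)-9-oxononyl]-4,5-bis(trimethylsilyloxy)phenyl}-2,6-dimethoxyphenyl)-9-(3,4-dimethoxyphenyl)nonan-1-one F9, and K2CO3 in MeOH removes the silyl groups to give 23. This elimination is not carbonyl-activated and may need prolonged heating.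

**Step 9.** The risks are incomplete condensation at near-equimolar ratio, reversal of the nitroaldol addition, and conjugate addition of a second nitroalkane to the product. The fallback separates addition from dehydration; it sets out from 11 and 18 and rejoins at 19. Catalytic tetramethylguanidine in THF at 0 °C gives the β-nitro alcohol 1-{3-[9-(3,4-dimethoxyphenyl)nonanoyl]-2,4-dimethoxyphenyl}-11-(2,6-dimethoxyphenyl)-1-hydroxy-2-nitroundecan-11-one F10 as a mixture of diastereomers. MsCl and Et3N (CH2Cl2, 0 °C) convert it into its methanesulfonate F11, which eliminates in the same flask to 19.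

**Step 5.** The risks are incomplete or misdirected lithiation of 8, and the hindered aryllithium acting as a base toward 6 (α-deprotonation, or cleavage of the N–O methyl group) in place of adding to it. The fallback swaps acyl substitution for carbonyl addition and oxidation; it sets out from 6 and 9 and rejoins at 10. i-Bu2AlH (THF, −78 °C) reduces 6 to 9-(3,4-dimethoxyphenyl)nonanal F12. Addition of 9 gives the racemic carbinol 1-[3-(dimethoxymethyl)-2,6-dimethoxyphenyl]-9-(3,4-dimethoxyphenyl)nonan-1-ol F13. Dess–Martin periodinane (buffered with NaHCO3) oxidises it to 10, which aqueous acid converts to 11 as in step 5.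

## Further compounds

F1 | step 10 | methyl 9-(2-bromo-4,5-dimethoxyphenyl)nonanoate | COC(=O)CCCCCCCCc1cc(OC)c(OC)cc1Br
F2 | step 10 | 9-(2-bromo-4,5-dimethoxyphenyl)-N-methoxy-N-methylnonanamide | CON(C)C(=O)CCCCCCCCc1cc(OC)c(OC)cc1Br
F3 | step 10 | 9-(2-bromo-4,5-dimethoxyphenyl)-1-(2,6-dimethoxyphenyl)nonan-1-one | COc1cccc(OC)c1C(=O)CCCCCCCCc1cc(OC)c(OC)cc1Br
F4 | step 10 | 1-bromo-2,4-dimethoxybenzene | COc1ccc(Br)c(OC)c1
F5 | step 10 | 1-(3-bromo-2,6-dimethoxyphenyl)-9-(3,4-dimethoxyphenyl)nonan-1-one | COc1ccc(Br)c(OC)c1C(=O)CCCCCCCCc1ccc(OC)c(OC)c1
F6 | step 10 | 9-(3,4-dimethoxyphenyl)-1-[2,6-dimethoxy-3-(4,4,5,5-tetramethyl-1,3,2-dioxaborolan-2-yl)phenyl]nonan-1-one | COc1ccc(B2OC(C)(C)C(C)(C)O2)c(OC)c1C(=O)CCCCCCCCc1ccc(OC)c(OC)c1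
F7 | step 10 | 1-(3-{2-[9-(2,6-dimethoxyphenyl)-9-oxononyl]-4,5-dimethoxyphenyl}-2,6-dimethoxyphenyl)-9-(3,4-dimethoxyphenyl)nonan-1-one (octa-O-methylgiganteone A) | O=C(CCCCCCCCc1cc(OC)c(OC)cc1-c1ccc(OC)c(C(=O)CCCCCCCCc2ccc(OC)c(OC)c2)c1OC)c1c(OC)cccc1OC
F8 | step 11 | racemic 1-(3-{2-[9-(2,6-dimethoxyphenyl)-9-oxononyl]-4,5-bis(trimethylsilyloxy)cyclohexa-2,4-dien-1-yl}-2,6-dimethoxyphenyl)-9-(3,4-dimethoxyphenyl)nonan-1-one | C[Si](C)(C)OC1=C(O[Si](C)(C)C)C=C(CCCCCCCCC(=O)c2c(OC)cccc2OC)C(c2ccc(OC)c(C(=O)CCCCCCCCc3ccc(OC)c(OC)c3)c2OC)C1
F9 | step 11 | 1-(3-{2-[9-(2,6-dimethoxyphenyl)-9-oxononyl]-4,5-bis(trimethylsilyloxy)phenyl}-2,6-dimethoxyphenyl)-9-(3,4-dimethoxyphenyl)nonan-1-one | O=C(CCCCCCCCc1cc(O[Si](C)(C)C)c(O[Si](C)(C)C)cc1-c1ccc(OC)c(C(=O)CCCCCCCCc2ccc(OC)c(OC)c2)c1OC)c1c(OC)cccc1OC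
F10 | step 9 | 1-{3-[9-(3,4-dimethoxyphenyl)nonanoyl]-2,4-dimethoxyphenyl}-11-(2,6-dimethoxyphenyl)-1-hydroxy-2-nitroundecan-11-one (mixture of diastereomers) | COc1ccc(C(O)C(CCCCCCCCC(=O)c2c(OC)cccc2OC)[N+](=O)[O-])c(OC)c1C(=O)CCCCCCCCc1ccc(OC)c(OC)c1
F11 | step 9 | methanesulfonate of F10 (mixture of diastereomers) | COc1ccc(C(OS(C)(=O)=O)C(CCCCCCCCC(=O)c2c(OC)cccc2OC)[N+](=O)[O-])c(OC)c1C(=O)CCCCCCCCc1ccc(OC)c(OC)c1
F12 | step 5 | 9-(3,4-dimethoxyphenyl)nonanal | O=CCCCCCCCCc1ccc(OC)c(OC)c1
F13 | step 5 | racemic 1-[3-(dimethoxymethyl)-2,6-dimethoxyphenyl]-9-(3,4-dimethoxyphenyl)nonan-1-ol | COC(OC)c1ccc(OC)c(C(O)CCCCCCCCc2ccc(OC)c(OC)c2)c1OC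
A1 | alternative 1 | 2-ethynyl-5-methoxyphenyl prop-2-ynoate | C#CC(=O)Oc1cc(OC)ccc1C#C
A2 | alternative 1 | bis(pinacolatoboryl)ethyne | CC1(C)OB(C#CB2OC(C)(C)C(C)(C)O2)OC1(C)C
A3 | alternative 1 | 3-methoxy-8,9-bis(4,4,5,5-tetramethyl-1,3,2-dioxaborolan-2-yl)-6H-benzo[c]chromen-6-one | COc1ccc2c(c1)oc(=O)c1cc(B3OC(C)(C)C(C)(C)O3)c(B3OC(C)(C)C(C)(C)O3)cc12
A4 | alternative 2 | 2-iodo-1,3-dimethoxy-4-[4,5-dimethoxy-2-(oct-7-en-1-yl)phenyl]benzene | COc1ccc(-c2cc(OC)c(OC)cc2CCCCCCC=C)c(OC)c1I
A5 | alternative 2 | 9-[8-(3,4-dimethoxyphenyl)octyl]-9-borabicyclo[3.3.1]nonane | COc1ccc(CCCCCCCCB2C3CCCC2CCC3)cc1OC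
A6 | alternative 2 | carbon monoxide | [C-]#[O+]
A7 | alternative 2 | 9-(3,4-dimethoxyphenyl)-1-{2,6-dimethoxy-3-[4,5-dimethoxy-2-(oct-7-en-1-yl)phenyl]phenyl}nonan-1-one | COc1ccc(-c2cc(OC)c(OC)cc2CCCCCCC=C)c(OC)c1C(=O)CCCCCCCCc1ccc(OC)c(OC)c1
A8 | alternative 3 | resorcinol (benzene-1,3-diol) | Oc1cccc(O)c1
A9 | alternative 3 | 2-bromo-4,5-dimethoxybenzoic acid | COc1cc(Br)c(C(=O)O)cc1OC
A10 | alternative 3 | 3-hydroxy-8,9-dimethoxy-6H-benzo[c]chromen-6-one | COc1cc2c(cc1OC)c(=O)oc1cc(O)ccc12
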